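The runs come from a simulation with constants of no real substance, and the scatter is random.

I am to read this flask at 5.0 h, 7.50 times as late as its last reading so far, so I want a ratio whose drift I can follow, not a curve to stretch.

- spring: E 2.2 M; L 2.2 M; the very flask that is asked about, followed so far
- flask: E 2.2 M; L 2.20 M; time 5.0 h

spring run (percent of the E charged)

| time / min | E / % | Z / % | X / % |
|---|---|---|---|
| 5.00 | 95 | 0 | 6 |
| 10.0 | 89 | 0 | 10 |
| 15.0 | 89 | 0 | 16 |
| 20.0 | 83 | 0 | 19 |
| 25.0 | 76 | 2 | 24 |
| 30.0 | 71 | 3 | 29 |
| 40.0 | 66 | 1 | 35 |

(readings scatter by 1.5 percentage points)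

- what may be going on: L <-> J; X + D -> Z; E <-> X; L -> D
- the reaction counts as stopped when no species that holds the E changes by six tenths of a point or more over the second half of the time

- why nothing more happens at 5.0 h, or that something still does (all of E has reacted / it is still moving / forward and back rates have come level / L has run out first)
- share of the E used up at 5.0 h
- Z at 5.0 h, in percent of the E charged
- X at 5.0 h, in percent of the E charged

I read the table row against row, from 20.0 min to 40.0 min: X gains 16 percentage points and Z gains 1 point, a gain within the scatter of 1.5 points, so what follows is rough. If Z comes from X one for one, by X + D -> Z, then the Z gained is the X used, and X was made 17.0 times as fast as it was used; this ratio, rate of X made over rate of X used at one moment, I call R, and X stands at its top where R comes down to one.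

Now I read the E column: 66% left at 40.0 min, taken as first order, gives a rate constant a of 0.623 h⁻¹. Holding the use steady and letting the making fall with E, from the middle of that stretch at 30.0 min to 5.0 h, I bring R down to 1.03, so my own reckoning puts X near its top at the reading, still high, with the flask still moving.

The forecast also says it is still moving, but it goes further than I do, with Z at 78% (48% to 94%), X at 12% (3% to 35%) and 92% of E used (82% to 99%), on the ground that “Z overtakes X and drains it”.

The flask gives: it is still moving, 79.5% of E used, Z 26.9%, X 52.6%.

    L ⇌ J (K = 1.00, k = 3.79 × 10⁻⁴ s⁻¹)
    X + D → Z (k = 5.45 × 10⁻⁵ L mol⁻¹ s⁻¹)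
    E ⇌ X (K = 3.10, k = 1.89 × 10⁻⁴ s⁻¹)
    L → D (k = 8.96 × 10⁻⁵ s⁻¹)

At 5.00 h, each step taken net, R stands at 0.360, down from the 17.0 read early and below one, so this flask is past the top of X, which has slipped from 59.2% at 2.50 h to 52.6% while Z is still climbing. The same flask read at 20 h holds X 17.1% and Z 76.9%, and the gains since 5.0 h, taken as in the first reckoning, give R = 0.288, lower than the 17.0 read early.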